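**Plan**

- Retrosynthesis (halimane numbering): the 7-acetate and the C20 methyl go back to a C20→O7 γ-lactone; the C8–C9 bond of ring B is cut to an epoxy alcohol with an ester-activated C9–H; C5–C6 is cut to a ring A enol triflate plus crotonaldehyde; C9–C10 is cut to 2,2-dimethylcyclohexanone plus a nitroalkene made from (R)-linalool.
- Forward: ring A is bought; a Michael addition joins C9 (carrying the side chain and C20) to C10; a Cr/Ni coupling joins C6–C8 to C5; ring B closes last, followed in the same flask by the temporary lactone ring.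
- Enabling feature: C9 lies between the C5=C10 double bond of ring A and the C20 carboxyl, so it holds the only acidic C–H, and the chain C9–C10=C5–C6–C7–C8 puts it within a six-membered ring of the distal carbon of a C7–C8 epoxide.
- Stereochemistry: C13 from (R)-linalool; C6 from CBS reduction; C7/C8 from matched Sharpless epoxidation; C8 is inverted and C9 set in the ring closure. The C20 ester and the lactone are removed afterwards (lactol, Wolff–Kishner) to leave the methyl group.

Key step: step 12

Remark: atoms are numbered as in halimane (ring A = C1–C5, C10; ring B = C5–C10; side chain C11–C16; C17 on C8; C18/C19 on C4; C20 on C9). C9, and C10 or C6 while sp3, are epimeric mixtures up to step 11; this is harmless because C9 is planarised in step 12.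

**Route**

Step 1
Reactants: 1 (R)-(−)-linalool
Product: 2 (R)-linalool triethylsilyl ether
Conditions: Et3SiOTf, 2,6-lutidine, CH2Cl2, −78 → 0 °C
Reagents that add atoms: triethylsilyl trifluoromethanesulfonate (CC[Si](CC)(CC)OS(=O)(=O)C(F)(F)F)
Why: Silylation of the hindered tertiary allylic alcohol with a silyl triflate is standard and masks the hydroxyl for the base and organometallic steps; C13 is untouched.

Step 2
Reactants: 2 (R)-linalool triethylsilyl ether
Product: 4 (4R)-4-methyl-4-(triethylsilyloxy)hex-5-enal, via secondary ozonide 3 (not isolated)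
Conditions: O3 (1 equiv), CH2Cl2, −78 °C; PPh3, −78 → 23 °C
Reagents that add atoms: ozone ([O-][O+]=O)
Why: Ozonolysis with reductive work-up; the electron-rich trisubstituted alkene should react much faster than the vinyl group next to the quaternary silyloxy carbon, so one equivalent of ozone should cleave only the former.

Step 3
Reactants: 4 (4R)-4-methyl-4-(triethylsilyloxy)hex-5-enal
Product: 6 (1E,5R)-5-methyl-1-nitro-5-(triethylsilyloxy)hepta-1,6-diene, via nitro alcohol 5 (not isolated)
Conditions: MeNO2 (5 equiv), 1,1,3,3-tetramethylguanidine (0.1 equiv), THF, 0 °C; then MsCl, Et3N, CH2Cl2, 0 °C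
Reagents that add atoms: nitromethane (C[N+](=O)[O-])
Why: Henry (nitroaldol) addition followed by mesylation and E1cB elimination should give the thermodynamically favoured (E)-nitroalkene; the nitromethane carbon becomes C20.

Step 4
Reactants: 7 2,2-dimethylcyclohexanone; 6 (1E,5R)-5-methyl-1-nitro-5-(triethylsilyloxy)hepta-1,6-diene
Product: 9 2,2-dimethyl-6-[(5R)-5-methyl-1-nitro-5-(triethylsilyloxy)hept-6-en-2-yl]cyclohexan-1-one, via lithium enolate 8 (not isolated)
Conditions: 7, LiN(iPr)2, THF, −78 °C; add 6, −78 °C; AcOH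
Reagents that add atoms: none
Why: Michael addition of a ketone lithium enolate (only one α-carbon of 7 bears hydrogen) to a nitroalkene forms the C9–C10 bond; the new centres at C9 and C10 need no control because both become sp2 later (steps 7 and 12).

Step 5
Reactants: 9 2,2-dimethyl-6-[(5R)-5-methyl-1-nitro-5-(triethylsilyloxy)hept-6-en-2-yl]cyclohexan-1-one
Product: 10 (5R)-2-(3,3-dimethyl-2-oxocyclohexyl)-5-methyl-5-(triethylsilyloxy)hept-6-enoic acid
Conditions: NaNO2 (3 equiv), AcOH (10 equiv), DMSO, 35 °C
Reagents that add atoms: sodium nitrite ([Na+].[O-]N=O)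
Why: Nitrite-mediated Nef-type oxidation of a primary nitroalkane to the carboxylic acid (through the nitrolic acid) under mildly acidic conditions that the ketone, the vinyl group and the silyl ether should tolerate.

Step 6
Reactants: 10 (5R)-2-(3,3-dimethyl-2-oxocyclohexyl)-5-methyl-5-(triethylsilyloxy)hept-6-enoic acid
Product: 11 tert-butyl (5R)-2-(3,3-dimethyl-2-oxocyclohexyl)-5-methyl-5-(triethylsilyloxy)hept-6-enoate
Conditions: O-tert-butyl-N,N'-diisopropylisourea (3 equiv), CH2Cl2, 23 °C
Reagents that add atoms: O-tert-butyl-N,N'-diisopropylisourea (CC(C)NC(=NC(C)C)OC(C)(C)C)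
Why: Neutral tert-butyl esterification with an isourea; the tert-butyl ester is chosen because it should not lactonise onto the later C6 hydroxyl, yet it is expelled in step 12.

Step 7
Reactants: 11 tert-butyl (5R)-2-(3,3-dimethyl-2-oxocyclohexyl)-5-methyl-5-(triethylsilyloxy)hept-6-enoate
Product: 13 tert-butyl (5R)-2-[3,3-dimethyl-2-(trifluoromethylsulfonyloxy)cyclohex-1-en-1-yl]-5-methyl-5-(triethylsilyloxy)hept-6-enoate, via potassium enolate 12 (not isolated)
Conditions: KN(SiMe3)2, THF, −78 → 0 °C; PhNTf2, −78 → 0 °C
Reagents that add atoms: N-phenylbis(trifluoromethanesulfonimide) (FC(F)(F)S(=O)(=O)N(c1ccccc1)S(=O)(=O)C(F)(F)F)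
Why: Enol triflate formation from the thermodynamic ketone enolate, which can only form toward C10, so the C5=C10 double bond of ring A is placed regiospecifically.

Step 8
Reactants: 13 enol triflate; 14 (E)-crotonaldehyde
Product: 15 tert-butyl (5R)-2-{2-[(2E)-1-hydroxybut-2-en-1-yl]-3,3-dimethylcyclohex-1-en-1-yl}-5-methyl-5-(triethylsilyloxy)hept-6-enoate
Conditions: 14 (3 equiv), CrCl2 (5 equiv), NiCl2 (2 mol %), DMF, 23 °C
Reagents that add atoms: none
Why: Nozaki–Hiyama–Kishi coupling (oxidative addition of the enol triflate to zerovalent nickel, transmetallation to trivalent chromium, 1,2-addition to the enal) forms C5–C6 under neutral conditions that leave the ester and its acidic C9–H alone; the C6 configuration is irrelevant here.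

Step 9
Reactants: 15 doubly allylic alcohol
Product: 16 tert-butyl (5R)-2-{2-[(2E)-but-2-enoyl]-3,3-dimethylcyclohex-1-en-1-yl}-5-methyl-5-(triethylsilyloxy)hept-6-enoate
Conditions: Dess–Martin periodinane, NaHCO3, CH2Cl2, 0 → 23 °C
Reagents that add atoms: none
Why: Dess–Martin oxidation of the doubly allylic alcohol to the cross-conjugated dienone under buffered, non-basic conditions, so that C9–H is not deprotonated (which would start a premature Michael ring closure).

Step 10
Reactants: 16 dienone
Product: 17 tert-butyl (5R)-2-{2-[(1R,2E)-1-hydroxybut-2-en-1-yl]-3,3-dimethylcyclohex-1-en-1-yl}-5-methyl-5-(triethylsilyloxy)hept-6-enoate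
Conditions: (S)-2-methyl-CBS-oxazaborolidine (0.2 equiv), catecholborane (1.5 equiv), toluene, −78 °C
Reagents that add atoms: none
Why: Corey–Bakshi–Shibata reduction; the twisted, fully substituted cyclohexenyl group should act as the large substituent and the propenyl group as the small one, so the (S)-catalyst should give the (6R)-carbinol, and catecholborane is used to spare the alkenes.

Step 11
Reactants: 17 (6R)-dienol
Product: 18 tert-butyl (5R)-2-{2-[(S)-hydroxy((2S,3S)-3-methyloxiran-2-yl)methyl]-3,3-dimethylcyclohex-1-en-1-yl}-5-methyl-5-(triethylsilyloxy)hept-6-enoate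
Conditions: Ti(OiPr)4 (0.2 equiv), L-(+)-diisopropyl tartrate (0.25 equiv), tBuOOH (2 equiv), 4 Å molecular sieves, CH2Cl2, −20 °C
Reagents that add atoms: tert-butyl hydroperoxide (CC(C)(C)OO)
Why: Sharpless asymmetric epoxidation of a secondary allylic alcohol in the matched sense; the (6R)-carbinol with L-(+)-tartrate should give the erythro trans-epoxy alcohol (6S,7S,8S by CIP, C6 unchanged in space), the hindered tetrasubstituted ring alkene being a much poorer partner than the (E)-propenyl group.

Step 12
Reactants: 18 epoxy alcohol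
Product: 21 (6S,7R,8S,9S,13R)-6-hydroxy-13-(triethylsilyloxy)halima-5(10),14-dien-20,7-olide, via dipotassium dianion 19 (not isolated), via ring-closed dialkoxide 20 (not isolated)
Conditions: add 18 to KN(SiMe3)2 (2.4 equiv), THF, −78 °C; −78 → 23 °C; then 45 °C; aq. NH4Cl
Reagents that add atoms: none
Why: The first equivalent of base makes the C6 alkoxide (which cannot leave, so the vinylogous β-elimination open to a protected C6 oxygen is shut, as in a Fráter–Seebach dianion) and the second removes the only acidic C–H, at C9, to give the ester dienolate 19, whose C9 opens the epoxide at C8 with inversion, after which the C7 alkoxide displaces tert-butoxide to give the γ-lactone. The closest known reaction type is the Stork epoxynitrile cyclisation, here with an ester dienolate as the carbon nucleophile. Ring B closes in the 6-endo mode at the distal epoxide carbon (attack at C7 would need a five-membered ring through a dienolate whose C9, C10, C5 and C6 are coplanar, the disfavoured enolendo geometry), and the lactone ring closes by 5-exo-trig acyl substitution. C8 is fixed by SN2 inversion of the epoxide from step 11 and C7 is untouched; at C9 the half-chair transition state enforced by the anti C9···C8–O alignment (C7–O pseudo-equatorial, C6–O pseudo-axial, C8 methyl pseudo-equatorial) is expected to carry the bulky potassium ester enolate outside (pseudo-equatorial, next to C1) and the CH2 chain inside (pseudo-axial), because the inside position faces C6; this places C20 cis to O7 as the target requires. The step needs C- over O-alkylation (only C9 can reach C8 through a six-membered ring) and C9 face selectivity; only the desired C9 epimer can lactonise, which also marks it for separation.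

Step 13
Reactants: 21 hydroxy γ-lactone
Product: 22 (6S,7R,8S,9S,13R)-20,7-epoxy-13-(triethylsilyloxy)halima-5(10),14-diene-6,20-diol (lactol; both C20 anomers)
Conditions: iBu2AlH (3 equiv), CH2Cl2, −78 °C; aq. KNaC4H4O6 (potassium sodium tartrate)
Reagents that add atoms: none
Why: Low-temperature reduction of a lactone to the lactol with iBu2AlH, which should stop at the aluminium hemiacetal; one equivalent is consumed by the free 6-hydroxyl.

Step 14
Reactants: 22 lactol
Product: 24 (6S,7R,8S,9R,13R)-halima-5(10),14-diene-6,7,13-triol, via hydrazone 23 (not isolated)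
Conditions: N2H4·H2O, KOH, diethylene glycol, 130 °C then 200 °C
Reagents that add atoms: none
Why: Wolff–Kishner (Huang–Minlon) reduction of the lactol through the hydrazone of its open hydroxy aldehyde should turn C20 into the methyl group and free O7; the hot alkali is also expected to cleave the triethylsilyl ether, and no stereocentre is epimerisable (C9 is quaternary).

Step 15
Reactants: 24 triol
Product: 25 (6S,7R,8S,9R,13R)-6,13-dihydroxyhalima-5(10),14-dien-7-yl acetate (target)
Conditions: Ac2O (1.1 equiv), pyridine, CH2Cl2, 0 °C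
Reagents that add atoms: acetic anhydride (CC(=O)OC(C)=O)
Why: Selective acylation; the equatorial 7-hydroxyl should react faster than the pseudo-axial allylic 6-hydroxyl, which is screened by the C4 gem-dimethyl group, and far faster than the tertiary 13-hydroxyl.

**Compound list**

1 | (R)-(−)-linalool, (3R)-3,7-dimethylocta-1,6-dien-3-ol | C=C[C@](C)(O)CCC=C(C)C | starting material
2 | (R)-linalool triethylsilyl ether | C=C[C@](C)(O[Si](CC)(CC)CC)CCC=C(C)C | intermediate
3 | secondary ozonide (1,2,4-trioxolane) of 2 at the trisubstituted alkene | C=C[C@](C)(O[Si](CC)(CC)CC)CCC1OOC(C)(C)O1 | intermediate (not isolated)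
4 | (4R)-4-methyl-4-(triethylsilyloxy)hex-5-enal | C=C[C@](C)(O[Si](CC)(CC)CC)CCC=O | intermediate
5 | (5R)-5-methyl-1-nitro-5-(triethylsilyloxy)hept-6-en-2-ol (both C2 epimers) | C=C[C@](C)(O[Si](CC)(CC)CC)CCC(O)C[N+](=O)[O-] | intermediate (not isolated)
6 | (1E,5R)-5-methyl-1-nitro-5-(triethylsilyloxy)hepta-1,6-diene | C=C[C@](C)(O[Si](CC)(CC)CC)CC/C=C/[N+](=O)[O-] | intermediate
7 | 2,2-dimethylcyclohexanone | CC1(C)CCCCC1=O | starting material
8 | lithium 6,6-dimethylcyclohex-1-en-1-olate | [Li+].[O-]C1=CCCCC1(C)C | intermediate (not isolated)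
9 | 2,2-dimethyl-6-[(5R)-5-methyl-1-nitro-5-(triethylsilyloxy)hept-6-en-2-yl]cyclohexan-1-one (epimers at C9 and C10) | C=C[C@](C)(O[Si](CC)(CC)CC)CCC(C[N+](=O)[O-])C1CCCC(C)(C)C1=O | intermediate
10 | (5R)-2-(3,3-dimethyl-2-oxocyclohexyl)-5-methyl-5-(triethylsilyloxy)hept-6-enoic acid (epimers at C9 and C10) | C=C[C@](C)(O[Si](CC)(CC)CC)CCC(C(=O)O)C1CCCC(C)(C)C1=O | intermediate
11 | tert-butyl (5R)-2-(3,3-dimethyl-2-oxocyclohexyl)-5-methyl-5-(triethylsilyloxy)hept-6-enoate (epimers at C9 and C10) | C=C[C@](C)(O[Si](CC)(CC)CC)CCC(C(=O)OC(C)(C)C)C1CCCC(C)(C)C1=O | intermediate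
12 | potassium enolate of 11 (C5–O, C5=C10) | [K+].C=C[C@](C)(O[Si](CC)(CC)CC)CCC(C(=O)OC(C)(C)C)C1=C([O-])C(C)(C)CCC1 | intermediate (not isolated)
13 | tert-butyl (5R)-2-[3,3-dimethyl-2-(trifluoromethylsulfonyloxy)cyclohex-1-en-1-yl]-5-methyl-5-(triethylsilyloxy)hept-6-enoate (C9 epimers) | C=C[C@](C)(O[Si](CC)(CC)CC)CCC(C(=O)OC(C)(C)C)C1=C(OS(=O)(=O)C(F)(F)F)C(C)(C)CCC1 | intermediate
14 | (E)-crotonaldehyde, (2E)-but-2-enal | C/C=C/C=O | starting material
15 | tert-butyl (5R)-2-{2-[(2E)-1-hydroxybut-2-en-1-yl]-3,3-dimethylcyclohex-1-en-1-yl}-5-methyl-5-(triethylsilyloxy)hept-6-enoate (epimers at C6 and C9) | C=C[C@](C)(O[Si](CC)(CC)CC)CCC(C(=O)OC(C)(C)C)C1=C(C(O)/C=C/C)C(C)(C)CCC1 | intermediate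
16 | tert-butyl (5R)-2-{2-[(2E)-but-2-enoyl]-3,3-dimethylcyclohex-1-en-1-yl}-5-methyl-5-(triethylsilyloxy)hept-6-enoate (C9 epimers) | C=C[C@](C)(O[Si](CC)(CC)CC)CCC(C(=O)OC(C)(C)C)C1=C(C(=O)/C=C/C)C(C)(C)CCC1 | intermediate
17 | tert-butyl (5R)-2-{2-[(1R,2E)-1-hydroxybut-2-en-1-yl]-3,3-dimethylcyclohex-1-en-1-yl}-5-methyl-5-(triethylsilyloxy)hept-6-enoate (C9 epimers) | C=C[C@](C)(O[Si](CC)(CC)CC)CCC(C(=O)OC(C)(C)C)C1=C([C@H](O)/C=C/C)C(C)(C)CCC1 | intermediate
18 | tert-butyl (5R)-2-{2-[(S)-hydroxy((2S,3S)-3-methyloxiran-2-yl)methyl]-3,3-dimethylcyclohex-1-en-1-yl}-5-methyl-5-(triethylsilyloxy)hept-6-enoate (C9 epimers) | C=C[C@](C)(O[Si](CC)(CC)CC)CCC(C(=O)OC(C)(C)C)C1=C([C@H](O)[C@@H]2O[C@H]2C)C(C)(C)CCC1 | intermediate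
19 | dipotassium dianion of 18 (C6 alkoxide and ester dienolate, C9 planar) | [K+].[K+].C=C[C@](C)(O[Si](CC)(CC)CC)CCC(=C([O-])OC(C)(C)C)C1=C([C@H]([O-])[C@@H]2O[C@H]2C)C(C)(C)CCC1 | intermediate (not isolated)
20 | dipotassium 6,7-dialkoxide of tert-butyl (6S,7R,8S,9S,13R)-6,7-dihydroxy-13-(triethylsilyloxy)halima-5(10),14-dien-20-oate | [K+].[K+].C=C[C@](C)(O[Si](CC)(CC)CC)CC[C@@]1(C(=O)OC(C)(C)C)C2=C([C@H]([O-])[C@H]([O-])[C@H]1C)C(C)(C)CCC2 | intermediate (not isolated)
21 | (6S,7R,8S,9S,13R)-6-hydroxy-13-(triethylsilyloxy)halima-5(10),14-dien-20,7-olide (the 9S descriptor reflects only the priority of the C20 carbonyl; the centre is that of the target) | C=C[C@](C)(O[Si](CC)(CC)CC)CC[C@@]1(C3=O)C2=C([C@H](O)[C@H](O3)[C@H]1C)C(C)(C)CCC2 | intermediate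
22 | (6S,7R,8S,9S,13R)-20,7-epoxy-13-(triethylsilyloxy)halima-5(10),14-diene-6,20-diol (lactol, both C20 anomers, anomeric centre left unspecified) | C=C[C@](C)(O[Si](CC)(CC)CC)CC[C@@]1(C3O)C2=C([C@H](O)[C@H](O3)[C@H]1C)C(C)(C)CCC2 | intermediate
23 | hydrazone of (6S,7R,8S,9S,13R)-6,7-dihydroxy-13-(triethylsilyloxy)halima-5(10),14-dien-20-al | C=C[C@](C)(O[Si](CC)(CC)CC)CC[C@@]1(C=NN)C2=C([C@H](O)[C@H](O)[C@H]1C)C(C)(C)CCC2 | intermediate (not isolated)
24 | (6S,7R,8S,9R,13R)-halima-5(10),14-diene-6,7,13-triol | C=C[C@](C)(O)CC[C@@]1(C)C2=C([C@H](O)[C@H](O)[C@H]1C)C(C)(C)CCC2 | intermediate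
25 | (6S,7R,8S,9R,13R)-6,13-dihydroxyhalima-5(10),14-dien-7-yl acetate | C=C[C@](C)(O)CC[C@@]1(C)C2=C([C@H](O)[C@H](OC(C)=O)[C@H]1C)C(C)(C)CCC2 | target

**Step count and risks**

Total step count: 15. Longest linear sequence: 15 steps (1 → 25); compounds 7 and 14 are bought and enter at steps 4 and 8.

The ring closure (step 12) is the most exposed step. The control over which C9 substituent sits inside the forming ring may be weak, giving the C9 epimer, and the hindered dienolate may open the epoxide too slowly, so that reversible Payne migration or decomposition takes over. The fallback changes the activation from anionic to Lewis-acidic and sets out from 18. LiN(iPr)2 with Me3SiCl present (THF, −78 °C) should silylate both the C6 oxygen and the ester enolate to give the bis-silyl ketene acetal F1. BF3·OEt2 (CH2Cl2, −78 → 0 °C) should then open the epoxide at C8 by Mukaiyama-type attack of the ketene acetal through the same chair-like array and, with loss of the tert-butyl group as isobutene, close the lactone to the 6-O-trimethylsilyl lactone F2. K2CO3 in MeOH should remove the silyl ether, and the route is rejoined at 21.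

The C5–C6 coupling (step 8) may fail through slow oxidative addition and transmetallation at the fully substituted enol triflate flanked by the quaternary C4, leading to reduction of the triflate or no coupling. The fallback sets out from 13 and replaces addition and oxidation by one carbonylative step: Pd(PPh3)4, LiCl, CO (1 atm) and tributyl[(E)-prop-1-enyl]stannane in THF at 55 °C (carbonylative Stille coupling) should give the dienone directly, rejoining the route at 16 and making step 9 unnecessary.

The final monoacetylation (step 15) may lose site selectivity between O6 and O7 or suffer acyl migration across the cis-diol. The fallback sets out from 24 and uses tin-directed acylation instead of relying on inherent rates: Bu2SnO (toluene, reflux, water removal) should give the 6,7-O-dibutylstannylene acetal F3, in which the equatorial O7 is the activated oxygen; acetyl chloride (CH2Cl2, 0 °C) should then acylate O7 only, coming back to the route at 25.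

Further compounds
F1 | step 12 | tert-butyl trimethylsilyl ketene acetal of 18 with the C6 hydroxyl as trimethylsilyl ether | C=C[C@](C)(O[Si](CC)(CC)CC)CCC(=C(O[Si](C)(C)C)OC(C)(C)C)C1=C([C@H](O[Si](C)(C)C)[C@@H]2O[C@H]2C)C(C)(C)CCC1
F2 | step 12 | (6S,7R,8S,9S,13R)-13-(triethylsilyloxy)-6-(trimethylsilyloxy)halima-5(10),14-dien-20,7-olide | C=C[C@](C)(O[Si](CC)(CC)CC)CC[C@@]1(C3=O)C2=C([C@H](O[Si](C)(C)C)[C@H](O3)[C@H]1C)C(C)(C)CCC2
F0 | step 8 | none | none
F3 | step 15 | 6,7-O-dibutylstannylene acetal of 24 | C=C[C@](C)(O)CC[C@@]1(C)C2=C([C@@H]3O[Sn](CCCC)(CCCC)O[C@@H]3[C@H]1C)C(C)(C)CCC2
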